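## Retrosynthetic overview

- The target is all-E (6R)-7',8'-dihydro-ε,ψ-carotene. Its chain is cut by Wittig olefination at C11=C12 and C11'=C12' into the ring-bearing C15 phosphonium salt 17, the C10 dialdehyde 20 and the farnesyl phosphonium salt 19.
- The strategy rests on ring A: the tertiary stereocentre C6 lies between the gem-dimethyl carbon C1 and the ring alkene C4=C5, which is the pattern an allylic transposition from a leaving group on C4 leaves behind. C6–C7 is therefore cut to the (R)-picolinate 7 and the dienyl iodide 11, joined by anti SN2' substitution.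
- Ring A, the only ring, is made first by Robinson annulation. An oxazaborolidine reduction sets the C4 carbinol centre, which is then relayed to C6.

Key step: step 6

Remark: positions are given in carotenoid numbering (ring A C1–C6, chain from C7, primed numbers for the acyclic half). The (S)-configured oxazaborolidine is assumed to give the (R)-alcohol, with the α-methylated alkene arm of enone 4 acting as the larger ketone substituent.

## Route

Step 1
Reactants: 1 isobutyraldehyde; 2 pent-1-en-3-one
Product: 4 2,4,4-trimethylcyclohex-2-en-1-one, via 2,2-dimethyl-5-oxoheptanal 3 (not isolated)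
Conditions: conc. H2SO4 (cat.), toluene, 50 °C then reflux, Dean–Stark
Reagents that add atoms: none
Why: Acid-catalysed Robinson annulation, in which the enol of the aldehyde adds to the enone in Michael fashion and the keto-aldehyde closes by aldol condensation of the ethyl-ketone methylene onto the non-enolisable aldehyde, the only mode that gives a six-membered enone.

Step 2
Reactants: 4 2,4,4-trimethylcyclohex-2-en-1-one
Product: 5 (1R)-2,4,4-trimethylcyclohex-2-en-1-ol
Conditions: (S)-1-methyl-3,3-diphenyltetrahydro-1H,3H-pyrrolo[1,2-c][1,3,2]oxazaborole (10 mol %), BH3·SMe2, THF, −20 °C, slow addition of 4; MeOH quench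
Reagents that add atoms: none
Why: Corey–Bakshi–Shibata reduction, in which the catalyst–borane complex binds the carbonyl oxygen anti to the larger α-methylated alkene arm and delivers hydride 1,2 to one face, which should set the (R) carbinol centre (C4).

Step 3
Reactants: 5 (1R)-2,4,4-trimethylcyclohex-2-en-1-ol; 6 picolinic acid
Product: 7 (1R)-2,4,4-trimethylcyclohex-2-en-1-yl pyridine-2-carboxylate
Conditions: N,N'-dicyclohexylcarbodiimide, 4-(dimethylamino)pyridine (cat.), CH2Cl2, 0 °C to rt
Reagents that add atoms: none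
Why: Steglich esterification of the secondary allylic alcohol, which leaves the carbinol C–O bond untouched so that the (R) centre is retained.

Step 4
Reactants: 8 (E)-3-methylpent-2-en-4-yn-1-ol
Product: 9 tert-butyldimethylsilyl ether of (E)-3-methylpent-2-en-4-yn-1-ol
Conditions: t-BuMe2SiCl, imidazole, DMF, 0 °C to rt
Reagents that add atoms: tert-butyldimethylsilyl chloride, CC(C)(C)[Si](C)(C)Cl
Why: Imidazole-promoted silylation of the primary alcohol, which masks the hydroxyl against Cp2Zr(H)Cl and t-BuLi in the next two steps.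

Step 5
Reactants: 9 tert-butyldimethylsilyl ether of (E)-3-methylpent-2-en-4-yn-1-ol
Product: 11 tert-butyldimethylsilyl ether of (2E,4E)-5-iodo-3-methylpenta-2,4-dien-1-ol, via dienylzirconocene chloride 10 (not isolated)
Conditions: Cp2Zr(H)Cl (1.3 equiv), THF, rt, dark; then I2, 0 °C
Reagents that add atoms: iodine, II
Why: Hydrozirconation–iodination, in which Zr–H adds syn across the terminal alkyne with zirconium on the terminal carbon and iodinolysis proceeds with retention, so the new alkene should be E while the trisubstituted alkene stays untouched.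

Step 6
Reactants: 11 tert-butyldimethylsilyl ether of (2E,4E)-5-iodo-3-methylpenta-2,4-dien-1-ol; 7 (1R)-2,4,4-trimethylcyclohex-2-en-1-yl pyridine-2-carboxylate
Product: 15 tert-butyldimethylsilyl ether of (2E,4E)-3-methyl-5-[(1R)-2,6,6-trimethylcyclohex-2-en-1-yl]penta-2,4-dien-1-ol, via dienyllithium 12 (not isolated), via dienylmagnesium bromide 13 (not isolated), via dienylcopper 14 (not isolated)
Conditions: 11 (2 equiv), t-BuLi (4 equiv), Et2O, −78 °C; MgBr2 (4 equiv), −78 to 0 °C; CuBr·SMe2 (2 equiv), THF, 0 °C; then 7, 0 °C to rt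
Reagents that add atoms: none
Why: Iodine–lithium exchange, then transmetalation to magnesium and to monovalent copper, gives a dienylcopper·MgBr2 reagent; magnesium held between the pyridine nitrogen and the carbonyl oxygen of 7 makes the picolinate a good, pseudoaxial leaving group, copper binds the C5=C6 alkene on the face opposite the C4–O bond, oxidative addition gives a C6-bound allylcopper species of trivalent copper, and reductive elimination forms C6–C7 with the ring alkene moved to C4=C5. The closest known reaction type is the anti SN2' substitution of secondary allylic picolinates by aryl- and alkenylcopper reagents, applied here to a dienyl group. No ring is closed. The one new stereocentre, C6, is controlled by the C4 carbinol centre through anti 1,3-chirality transfer, so the (R) ester should give the (R) product. The step needs γ over α regioselectivity, anti facial selectivity and retention of the 2E,4E geometry of the transferred group; the chelating leaving group secures the first two and the configurational stability of alkenyl–copper bonds at 0 °C secures the third. The attacked carbon is neopentyl but carries only hydrogen, and the excess MgBr2 keeps the ester activated so that substitution should outpace addition to its carbonyl group.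

Step 7
Reactants: 15 tert-butyldimethylsilyl ether of (2E,4E)-3-methyl-5-[(1R)-2,6,6-trimethylcyclohex-2-en-1-yl]penta-2,4-dien-1-ol
Product: 16 (2E,4E)-3-methyl-5-[(1R)-2,6,6-trimethylcyclohex-2-en-1-yl]penta-2,4-dien-1-ol
Conditions: Bu4NF, THF, 0 °C to rt; aq. NH4Cl work-up
Reagents that add atoms: none
Why: Fluoride-mediated desilylation driven by the strong Si–F bond, under conditions that touch neither the diene, the ring alkene nor the C6 centre.

Step 8
Reactants: 16 (2E,4E)-3-methyl-5-[(1R)-2,6,6-trimethylcyclohex-2-en-1-yl]penta-2,4-dien-1-ol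
Product: 17 [(2E,4E)-3-methyl-5-[(1R)-2,6,6-trimethylcyclohex-2-en-1-yl]penta-2,4-dien-1-yl]triphenylphosphonium bromide
Conditions: PPh3·HBr, MeOH, 0 °C to rt, dark; crystallisation
Reagents that add atoms: triphenylphosphine hydrobromide, Br.c1ccc(cc1)P(c1ccccc1)c1ccccc1
Why: Phosphonium salt formation from an allylic alcohol by SN1-type substitution, in which the pentadienyl cation is captured by PPh3 at its unhindered primary terminus, the standard way to C15 Wittig salts, with C6 not involved.

Step 9
Reactants: 18 (2E,6E)-farnesyl bromide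
Product: 19 [(2E,6E)-3,7,11-trimethyldodeca-2,6,10-trien-1-yl]triphenylphosphonium bromide
Conditions: PPh3, toluene, rt
Reagents that add atoms: triphenylphosphine, c1ccc(cc1)P(c1ccccc1)c1ccccc1
Why: SN2 quaternisation of PPh3 by the primary allylic bromide at room temperature, which should leave the 2E,6E geometry intact.

Step 10
Reactants: 19 [(2E,6E)-3,7,11-trimethyldodeca-2,6,10-trien-1-yl]triphenylphosphonium bromide; 20 (2E,4E,6E)-2,7-dimethylocta-2,4,6-trienedial
Product: 23 (2E,4E,6E,8E,10E,14E)-2,7,11,15,19-pentamethylicosa-2,4,6,8,10,14,18-heptaenal, via farnesylidene ylide 21 (not isolated), via 8Z aldehyde 22 (not isolated)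
Conditions: 19, n-BuLi (1.0 equiv), THF, −78 to 0 °C; added slowly to 20 (3 equiv), THF–CH2Cl2, −40 °C to rt; then heptane, 90 °C, argon; chromatography with recovery of 20
Reagents that add atoms: none
Why: Wittig olefination forming C11'=C12', in which slow addition of the ylide to excess dialdehyde favours reaction at one formyl group only and the sterically hindered 8Z isomer should relax to 8E on heating.

Step 11
Reactants: 17 [(2E,4E)-3-methyl-5-[(1R)-2,6,6-trimethylcyclohex-2-en-1-yl]penta-2,4-dien-1-yl]triphenylphosphonium bromide; 23 (2E,4E,6E,8E,10E,14E)-2,7,11,15,19-pentamethylicosa-2,4,6,8,10,14,18-heptaenal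
Product: 26 all-E (6R)-7',8'-dihydro-ε,ψ-carotene, via C15 ylide 24 (not isolated), via 11Z carotene 25 (not isolated)
Conditions: NaOMe, MeOH–CH2Cl2, 0 °C to rt, argon, dim light; then heptane, reflux, argon; crystallisation
Reagents that add atoms: none
Why: Wittig olefination forming C11=C12, after which the hindered 11Z isomer should isomerise thermally to the all-E polyene, while C6 is remote from the ylide carbon and is not epimerised.

## Compound list

1 | isobutyraldehyde | CC(C)C=O | starting material
2 | pent-1-en-3-one | CCC(=O)C=C | starting material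
3 | 2,2-dimethyl-5-oxoheptanal | CCC(=O)CCC(C)(C)C=O | intermediate
4 | 2,4,4-trimethylcyclohex-2-en-1-one | CC1=CC(C)(C)CCC1=O | intermediate
5 | (1R)-2,4,4-trimethylcyclohex-2-en-1-ol | O[C@H]1C(C)=CC(C)(C)CC1 | intermediate
6 | picolinic acid (pyridine-2-carboxylic acid) | OC(=O)c1ccccn1 | starting material
7 | (1R)-2,4,4-trimethylcyclohex-2-en-1-yl pyridine-2-carboxylate | O=C(O[C@H]1C(C)=CC(C)(C)CC1)c1ccccn1 | intermediate
8 | (E)-3-methylpent-2-en-4-yn-1-ol | C#C/C(C)=C/CO | starting material
9 | tert-butyldimethylsilyl ether of (E)-3-methylpent-2-en-4-yn-1-ol | C#C/C(C)=C/CO[Si](C)(C)C(C)(C)C | intermediate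
10 | chlorobis(cyclopentadienyl)[(1E,3E)-5-(tert-butyldimethylsilyloxy)-3-methylpenta-1,3-dien-1-yl]zirconium | CC(C)(C)[Si](C)(C)OC/C=C(C)/C=C/[Zr](Cl)(C1C=CC=C1)C1C=CC=C1 | intermediate
11 | tert-butyldimethylsilyl ether of (2E,4E)-5-iodo-3-methylpenta-2,4-dien-1-ol | CC(C)(C)[Si](C)(C)OC/C=C(C)/C=C/I | intermediate
12 | [(1E,3E)-5-(tert-butyldimethylsilyloxy)-3-methylpenta-1,3-dien-1-yl]lithium | CC(C)(C)[Si](C)(C)OC/C=C(C)/C=C/[Li] | intermediate
13 | [(1E,3E)-5-(tert-butyldimethylsilyloxy)-3-methylpenta-1,3-dien-1-yl]magnesium bromide | CC(C)(C)[Si](C)(C)OC/C=C(C)/C=C/[Mg]Br | intermediate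
14 | [(1E,3E)-5-(tert-butyldimethylsilyloxy)-3-methylpenta-1,3-dien-1-yl]copper | CC(C)(C)[Si](C)(C)OC/C=C(C)/C=C/[Cu] | intermediate
15 | tert-butyldimethylsilyl ether of (2E,4E)-3-methyl-5-[(1R)-2,6,6-trimethylcyclohex-2-en-1-yl]penta-2,4-dien-1-ol | CC(C)(C)[Si](C)(C)OC/C=C(C)/C=C/[C@H]1C(C)=CCCC1(C)C | intermediate
16 | (2E,4E)-3-methyl-5-[(1R)-2,6,6-trimethylcyclohex-2-en-1-yl]penta-2,4-dien-1-ol | OC/C=C(C)/C=C/[C@H]1C(C)=CCCC1(C)C | intermediate
17 | [(2E,4E)-3-methyl-5-[(1R)-2,6,6-trimethylcyclohex-2-en-1-yl]penta-2,4-dien-1-yl]triphenylphosphonium bromide | [Br-].c1ccccc1[P+](c1ccccc1)(c1ccccc1)C/C=C(C)/C=C/[C@H]1C(C)=CCCC1(C)C | intermediate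
18 | (2E,6E)-farnesyl bromide ((2E,6E)-1-bromo-3,7,11-trimethyldodeca-2,6,10-triene) | CC(C)=CCC/C(C)=C/CC/C(C)=C/CBr | starting material
19 | [(2E,6E)-3,7,11-trimethyldodeca-2,6,10-trien-1-yl]triphenylphosphonium bromide | CC(C)=CCC/C(C)=C/CC/C(C)=C/C[P+](c1ccccc1)(c1ccccc1)c1ccccc1.[Br-] | intermediate
20 | (2E,4E,6E)-2,7-dimethylocta-2,4,6-trienedial | O=C/C(C)=C/C=C/C=C(C)/C=O | starting material
21 | [(2E,6E)-3,7,11-trimethyldodeca-2,6,10-trien-1-ylidene]triphenylphosphorane | CC(C)=CCC/C(C)=C/CC/C(C)=C/C=P(c1ccccc1)(c1ccccc1)c1ccccc1 | intermediate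
22 | (2E,4E,6E,8Z,10E,14E)-2,7,11,15,19-pentamethylicosa-2,4,6,8,10,14,18-heptaenal | CC(C)=CCC/C(C)=C/CC/C(C)=C/C=C\C(C)=C\C=C\C=C(C)\C=O | intermediate
23 | (2E,4E,6E,8E,10E,14E)-2,7,11,15,19-pentamethylicosa-2,4,6,8,10,14,18-heptaenal | CC(C)=CCC/C(C)=C/CC/C(C)=C/C=C/C(C)=C/C=C/C=C(C)/C=O | intermediate
24 | [(2E,4E)-3-methyl-5-[(1R)-2,6,6-trimethylcyclohex-2-en-1-yl]penta-2,4-dien-1-ylidene]triphenylphosphorane | c1ccccc1P(c1ccccc1)(c1ccccc1)=C/C=C(C)/C=C/[C@H]1C(C)=CCCC1(C)C | intermediate
25 | (6R,11Z)-7',8'-dihydro-ε,ψ-carotene | CC(C)=CCC/C(C)=C/CC/C(C)=C/C=C/C(C)=C/C=C/C=C(C)/C=C\C=C(C)\C=C\[C@H]1C(C)=CCCC1(C)C | intermediate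
26 | all-E (6R)-7',8'-dihydro-ε,ψ-carotene (CNP0213990.1) | CC(C)=CCC/C(C)=C/CC/C(C)=C/C=C/C(C)=C/C=C/C=C(C)/C=C/C=C(C)/C=C/[C@H]1C(C)=CCCC1(C)C | target

## Step count and risks

Total step count: 11. Longest linear sequence: 7 steps (steps 1, 2, 3, 6, 7, 8, 11).

Steps most likely to fail:

1. Step 6. Delivery of the dienyl group to the neopentyl γ-carbon may be outrun by α-substitution or by addition to the ester carbonyl, and any loss of anti selectivity would erode the configurational purity at C6. The fallback sets out from enone 4 and comes back at alcohol 16; it forms C6–C7 by an intramolecular sigmatropic shift. Reduction of 4 with the (R)-configured oxazaborolidine and BH3·SMe2 should give (S)-2,4,4-trimethylcyclohex-2-en-1-ol F1. Alkylation with KH and tributyl(iodomethyl)stannane gives tributyl({[(1S)-2,4,4-trimethylcyclohex-2-en-1-yl]oxy}methyl)stannane F2. Tin–lithium exchange with n-BuLi at −78 °C triggers a [2,3]-Wittig–Still rearrangement that forms the new bond on the face the C–O bond leaves, so the (S) ether should give [(1R)-2,6,6-trimethylcyclohex-2-en-1-yl]methanol F3. Dess–Martin oxidation buffered with NaHCO3, kept cold and base-free to avoid epimerisation, gives (1R)-2,6,6-trimethylcyclohex-2-ene-1-carbaldehyde F4. Horner–Wadsworth–Emmons reaction with the lithium anion of triethyl 3-methyl-4-phosphonocrotonate, followed by chromatography, gives ethyl (2E,4E)-3-methyl-5-[(1R)-2,6,6-trimethylcyclohex-2-en-1-yl]penta-2,4-dienoate F5, and i-Bu2AlH at −78 °C reduces it to 16.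

2. Step 10. Over-reaction at the second formyl group of the symmetrical dialdehyde and incomplete Z-to-E relaxation may lower the supply of 23. The fallback sets out from dialdehyde 20 and comes back at aldehyde 23; it replaces statistical control by a protecting group. Treatment of 20 with one equivalent of 2,2-dimethylpropane-1,3-diol and catalytic pyridinium p-toluenesulfonate in toluene gives (2E,4E,6E)-7-(5,5-dimethyl-1,3-dioxan-2-yl)-2-methylocta-2,4,6-trienal F6, separated from recovered 20 and the bis-acetal. Wittig reaction with ylide 21 gives 5,5-dimethyl-2-[(2E,4E,6E,8E,10E,14E)-7,11,15,19-tetramethylicosa-2,4,6,8,10,14,18-heptaen-2-yl]-1,3-dioxane F7 together with its 8Z isomer, 5,5-dimethyl-2-[(2E,4E,6E,8Z,10E,14E)-7,11,15,19-tetramethylicosa-2,4,6,8,10,14,18-heptaen-2-yl]-1,3-dioxane F8. Hydrolysis with aqueous oxalic acid in THF gives 22 and 23, and heating in heptane as in step 10 converts 22 into 23.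

3. Step 8. Ionisation of the dienylic alcohol under acid may scramble the 9E geometry or lose H6 by elimination, and the salt may fail to crystallise. The fallback sets out from alcohol 16 and comes back at target 26, replacing steps 8 and 11 by a phosphonate olefination. PBr3 with catalytic pyridine in Et2O at −20 °C gives (2E,4E)-5-bromo-3-methyl-1-[(1R)-2,6,6-trimethylcyclohex-2-en-1-yl]penta-1,3-diene F9. Michaelis–Becker reaction with NaP(O)(OEt)2 in THF at 0 °C gives diethyl [(2E,4E)-3-methyl-5-[(1R)-2,6,6-trimethylcyclohex-2-en-1-yl]penta-2,4-dien-1-yl]phosphonate F10. Deprotonation with NaN(SiMe3)2 in THF at −78 °C and Horner–Wadsworth–Emmons reaction with aldehyde 23 should give 26 with high E preference; any 11Z isomer 25 is equilibrated in hot heptane as in step 11.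

## Further compounds

F1 | step 6 | (1S)-2,4,4-trimethylcyclohex-2-en-1-ol | O[C@@H]1C(C)=CC(C)(C)CC1
F2 | step 6 | tributyl({[(1S)-2,4,4-trimethylcyclohex-2-en-1-yl]oxy}methyl)stannane | CCCC[Sn](CCCC)(CCCC)CO[C@@H]1C(C)=CC(C)(C)CC1
F3 | step 6 | [(1R)-2,6,6-trimethylcyclohex-2-en-1-yl]methanol | OC[C@H]1C(C)=CCCC1(C)C
F4 | step 6 | (1R)-2,6,6-trimethylcyclohex-2-ene-1-carbaldehyde | O=C[C@H]1C(C)=CCCC1(C)C
F5 | step 6 | ethyl (2E,4E)-3-methyl-5-[(1R)-2,6,6-trimethylcyclohex-2-en-1-yl]penta-2,4-dienoate | CCOC(=O)/C=C(C)/C=C/[C@H]1C(C)=CCCC1(C)C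
F6 | step 10 | (2E,4E,6E)-7-(5,5-dimethyl-1,3-dioxan-2-yl)-2-methylocta-2,4,6-trienal | O=C/C(C)=C/C=C/C=C(C)/C1OCC(C)(C)CO1
F7 | step 10 | 5,5-dimethyl-2-[(2E,4E,6E,8E,10E,14E)-7,11,15,19-tetramethylicosa-2,4,6,8,10,14,18-heptaen-2-yl]-1,3-dioxane | CC(C)=CCC/C(C)=C/CC/C(C)=C/C=C/C(C)=C/C=C/C=C(C)/C1OCC(C)(C)CO1
F8 | step 10 | 5,5-dimethyl-2-[(2E,4E,6E,8Z,10E,14E)-7,11,15,19-tetramethylicosa-2,4,6,8,10,14,18-heptaen-2-yl]-1,3-dioxane | CC(C)=CCC/C(C)=C/CC/C(C)=C/C=C\C(C)=C\C=C\C=C(C)\C1OCC(C)(C)CO1
F9 | step 8 | (2E,4E)-5-bromo-3-methyl-1-[(1R)-2,6,6-trimethylcyclohex-2-en-1-yl]penta-1,3-diene | BrC/C=C(C)/C=C/[C@H]1C(C)=CCCC1(C)C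
F10 | step 8 | diethyl [(2E,4E)-3-methyl-5-[(1R)-2,6,6-trimethylcyclohex-2-en-1-yl]penta-2,4-dien-1-yl]phosphonate | CCOP(=O)(OCC)C/C=C(C)/C=C/[C@H]1C(C)=CCCC1(C)C
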